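**Retrosynthetic overview**
1. Target 43 ⇐ pentacycle 40 (nine-membered ring by N–C19 alkylation of the lactam; C2 and C18 by an Evans syn aldol on the C2 aldehyde; C11 deoxygenation) ⇐ tetracyclic enone lactam 28.
2. 28 ⇐ 27 by the key radical closure of the cycloheptenone: bond C6–C12 from an α-keto radical (ketone at C11, iodide at C12) and the enamide N–C7=C6.
3. 27 ⇐ spiro dihydropyridinone 18 (C5 alkylation with the benzyloxypropyl chain; lactam ring by amide/acetal condensation; C10 acetyl by nitrile oxide cycloaddition) ⇐ acid 14.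
4. 14 ⇐ Ireland–Claisen rearrangement (C8–C5 bond, 1,3-chirality transfer from C10–O) ⇐ bicyclic enone 9 ⇐ cyclopentenone (ring B) + malonate + bromomethylacrylic acid (ring A by aldol condensation).
5. Feature and ring order: C6, the bridgehead CH shared by the six-membered lactam and the cycloheptene, is the β-carbon of an enamide of that lactam, and its cycloheptene neighbour C12 is α to a temporary ketone at C11. Rings form in the order cyclopentane B, cyclopentene A, lactam, cycloheptene (key step), nine-membered ring.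

Key step: step 18

Atom numbers used below: C1 lactam C=O; C2 carbinol CH; C3, C4 the CH2CH2 link from C2 to C5; C5 quaternary carbon bearing C21H2O; C6 bridgehead CH; C7 lactam NCH2; C8 spiro carbon; C9=C10 ring alkene; C11, C12 cycloheptene CH2CH2 (C12 on C6); C13 CH2; C14 CHCO2Me; C15 ring-fusion CH; C16, C17 cyclopentene CH2CH2; C18 CHMe; C19 NCH2 of the nine-membered ring.

Assumption: acids 4 and 11, bromide 20 and imide 34 are taken as purchasable, and the sense of induction of the two chiral catalysts (steps 1 and 5) is taken from their usual models.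

**Route**

Step 1
Reactants: 1 cyclopent-2-en-1-one; 2 dimethyl malonate
Product: 3 dimethyl 2-[(1S)-3-oxocyclopentyl]propanedioate
Conditions: LiAl[(S)-BINOLate]2 (5 mol%), KOt-Bu (5 mol%), 4 Å molecular sieves, THF, rt
Reagents that add atoms: none
Why: Catalytic asymmetric Michael addition; the aluminium–lithium bis(binaphthoxide) activates the enone as Lewis acid and the malonate as base, and the (S)-ligand is expected to give the (S) centre C15 (the mirror-image ligand would serve if the sense were the opposite).

Step 2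
Reactants: 3 dimethyl 2-[(1S)-3-oxocyclopentyl]propanedioate; 4 2-(bromomethyl)prop-2-enoic acid
Product: 5 2-{2,2-bis(methoxycarbonyl)-2-[(1S)-3-oxocyclopentyl]ethyl}prop-2-enoic acid
Conditions: NaH (2.2 equiv), THF, 0 °C → rt; then 1 M HCl
Reagents that add atoms: none
Why: Malonate alkylation of the allylic bromide (SN2 or SN2' give the same product); only the malonate C–H and the carboxylic acid are deprotonated, so C15 is untouched and C14 becomes a gem-diester that carries no acidic hydrogen through the later base steps.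

Step 3
Reactants: 5 2-{2,2-bis(methoxycarbonyl)-2-[(1S)-3-oxocyclopentyl]ethyl}prop-2-enoic acid; 6 4-methoxybenzylamine
Product: 7 dimethyl 2-{2-[(4-methoxybenzyl)carbamoyl]prop-2-en-1-yl}-2-[(1S)-3-oxocyclopentyl]propanedioate
Conditions: DCC, HOBt (cat.), CH2Cl2, 0 °C → rt
Reagents that add atoms: none
Why: Carbodiimide amide coupling through the HOBt ester; the α-substituted acrylic acid is a poor Michael acceptor, so the amine is acylated and supplies the nitrogen of the later lactam.

Step 4
Reactants: 7 dimethyl 2-{2-[(4-methoxybenzyl)carbamoyl]prop-2-en-1-yl}-2-[(1S)-3-oxocyclopentyl]propanedioate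
Product: 9 bicyclic enone amide (diquinane with C8=C9 alkene, C10 ketone, C8 N-(4-methoxybenzyl)carboxamide, C14 gem-dimethyl ester, 15S), via keto amide 8 (not isolated)
Conditions: O3, CH2Cl2/MeOH, −78 °C; Me2S; then TsOH·H2O (0.1 equiv), PhMe, 80 °C
Reagents that add atoms: none
Why: Ozonolysis of the 1,1-disubstituted alkene gives the α-keto amide, and acid-catalysed intramolecular aldol condensation of the ring-ketone enol at C9 onto this ketone closes ring A (five-membered, the only unstrained mode) and dehydrates to the C8=C9 alkene conjugated with ketone and amide, so the oxygen brought in by ozone leaves again as water.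

Step 5
Reactants: 9 bicyclic enone amide
Product: 10 allylic alcohol (C10–OH, 10R, oxygen trans to H-15)
Conditions: (S)-2-methyl-CBS-oxazaborolidine (0.2 equiv), BH3·SMe2, THF, −20 °C; MeOH
Reagents that add atoms: none
Why: Corey–Bakshi–Shibata reduction under reagent control, where with the alkenyl side as the large group the (S)-catalyst is expected to give the (R) carbinol C10 with oxygen on the concave face (trans to H-15); ring closure of the new OH onto the C1 amide is not expected because a third five-membered ring at the sp2 carbon C9 would be strongly strained.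

Step 6
Reactants: 10 allylic alcohol; 11 3-(1,3-dioxolan-2-yl)propanoic acid
Product: 12 C10 allylic 3-(1,3-dioxolan-2-yl)propanoate
Conditions: DCC, DMAP (0.2 equiv), CH2Cl2, 0 °C → rt
Reagents that add atoms: none
Why: Steglich esterification of the secondary allylic alcohol; the amide N–H is not acylated under DMAP catalysis and C10 keeps its configuration.

Step 7
Reactants: 12 C10 allylic 3-(1,3-dioxolan-2-yl)propanoate
Product: 14 carboxylic acid with quaternary C8 (C8 bears the carboxamide trans to C16 and the C5H(CO2H)CH2(dioxolanyl) group cis to C16; alkene now C9=C10; C5 epimer mixture), via silyl ketene acetal 13 (not isolated)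
Conditions: LiN(i-Pr)2 (2.3 equiv), Me3SiCl (3 equiv), THF, −78 °C → 50 °C; aq. citric acid
Reagents that add atoms: none
Why: Ireland–Claisen rearrangement: after N–H deprotonation the ester is enolized and silylated, and the [3,3] shift forms C5–C8 suprafacially on the face that carried the C10–O bond, so C5 ends cis to C16 and the amide carbon C1 trans (a placement that alkylation from the convex face would not give) while the alkene moves to C9=C10; C5 forms as an epimer mixture that is re-set in step 12.

Step 8
Reactants: 14 carboxylic acid with quaternary C8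
Product: 15 tert-butyl ester of 14
Conditions: tert-butyl 2,2,2-trichloroacetimidate (2 equiv), CH2Cl2/cyclohexane, rt
Reagents that add atoms: tert-butyl 2,2,2-trichloroacetimidate, CC(C)(C)OC(=N)C(Cl)(Cl)Cl
Why: Acid-promoted O-alkylation of the carboxylic acid by the trichloroacetimidate (tert-butyl cation transfer); the carboxyl group is not activated, so no imide forms with the neighbouring amide, and the ester keeps C5 enolizable but inert in the next steps.

Step 9
Reactants: 15 tert-butyl ester
Product: 16 isoxazoline (3-methyl-4,5-dihydroisoxazole cis-fused at C10 (carbon) and C9 (oxygen) on the H-15 face)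
Conditions: MeC(Cl)=NOH (3 equiv, slow addition), Et3N, CH2Cl2, 0 °C → rt
Reagents that add atoms: N-hydroxyacetimidoyl chloride, CC(Cl)=NO
Why: 1,3-Dipolar cycloaddition of acetonitrile oxide to the only alkene; the oxygen should bond to the more substituted C9 and the carbon to C10, from the convex face (cis ring fusion), both new centres being lost again in step 10.

Step 10
Reactants: 16 isoxazoline
Product: 18 spiro enamide lactam enone (1-(4-methoxybenzyl)-3,4-dihydropyridin-2-one spiro at C8 with C6=C7, C5 H(CO2t-Bu) as epimer mixture, 10-acetyl on the C9=C10 alkene, C14 gem-dimethyl ester), via hydroxy ketone 17 (not isolated)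
Conditions: H2 (1 atm), Raney Ni, B(OH)3, MeOH/H2O 5:1, rt; then PPTS (0.5 equiv), PhMe, 100 °C
Reagents that add atoms: water, O
Why: Hydrogenolysis of the N–O bond and hydrolysis of the imine unmask the β-hydroxy methyl ketone (isoxazoline as aldol equivalent), which under mild acid dehydrates to the conjugated C9=C10 enone, while the dioxolane is exchanged by the amide N–H and loses ethylene glycol to give the six-membered enamide; the tert-butyl ester should survive pyridinium tosylate.

Step 11
Reactants: 18 spiro enamide lactam enone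
Product: 19 triisopropylsilyl enol ether of 18 (C10–C(OSi)=CH2)
Conditions: i-Pr3SiOTf (1.3 equiv), Et3N, CH2Cl2, 0 °C
Reagents that add atoms: triisopropylsilyl trifluoromethanesulfonate, CC(C)[Si](C(C)C)(C(C)C)OS(=O)(=O)C(F)(F)F
Why: Soft enolization of the methyl ketone with silyl triflate and amine gives the cross-conjugated 2-silyloxy diene, which masks the ketone against base and makes the C10 substituent bulky for the next step.

Step 12
Reactants: 19 triisopropylsilyl enol ether; 20 benzyl 3-bromopropyl ether
Product: 21 C5-alkylated spiro lactam (C5 bears CO2t-Bu cis to C9 and 3-(benzyloxy)propyl cis to C13)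
Conditions: KN(SiMe3)2 (1.1 equiv), THF, −78 °C; 20 (3 equiv), Bu4NI (0.3 equiv), DMPU, −78 → 0 °C
Reagents that add atoms: none
Why: Alkylation of the ester enolate (only C5–H is acidic); the enolate lies in the nearly planar dihydropyridinone, whose C9 face is covered by the silyloxyvinyl group that allylic strain holds over the ring, so the halide should enter from the C13 face and place the chain cis to C13 and the ester (later C21) cis to C9.

Step 13
Reactants: 21 C5-alkylated spiro lactam
Product: 22 C5 carboxylic acid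
Conditions: Me3SiOTf (3 equiv), 2,6-lutidine (5 equiv), CH2Cl2, 0 °C → rt; pH 5 buffer
Reagents that add atoms: none
Why: Silyl triflate cleavage of the tert-butyl ester (loss of isobutene, silyl ester hydrolysed on work-up) under non-protic conditions that should spare the enamide and the silyl enol ether.

Step 14
Reactants: 22 C5 carboxylic acid
Product: 24 C21 primary alcohol (C5–CH2OH), via acyl imidazolide 23 (not isolated)
Conditions: 1,1'-carbonyldiimidazole (2 equiv), THF, 50 °C; then NaBH4, H2O, 0 °C
Reagents that add atoms: none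
Why: Activation of the hindered acid as its acyl imidazolide and reduction with borohydride, which leaves methyl esters, lactam, enamide and silyl enol ether untouched.

Step 15
Reactants: 24 C21 primary alcohol
Product: 25 methyl ketone mono ester (C14 H(CO2Me) with the ester cis to C5; 10-acetyl; C21 alcohol)
Conditions: LiCl (5 equiv), H2O (3 equiv), DMSO, 150 °C
Reagents that add atoms: none
Why: Krapcho dealkoxycarbonylation: chloride demethylates one malonate ester, CO2 is lost and the ester enolate is protonated kinetically on the face of the lactam carbonyl C1, away from C5 and its propyl chain, so that the remaining ester stays cis to C5; the silyl enol ether is expected to be hydrolysed under these conditions.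

Step 16
Reactants: 25 methyl ketone mono ester
Product: 26 bis(triisopropylsilyl) compound (C21 silyl ether and silyl enol ether of the methyl ketone)
Conditions: i-Pr3SiOTf (2.5 equiv), Et3N (4 equiv), CH2Cl2, 0 °C → rt
Reagents that add atoms: triisopropylsilyl trifluoromethanesulfonate, CC(C)[Si](C(C)C)(C(C)C)OS(=O)(=O)C(F)(F)F
Why: Silyl triflate silylates the neopentyl alcohol and re-forms the kinetic silyl enol ether of the methyl ketone in one operation; triethylamine does not touch the C14 ester hydrogen.

Step 17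
Reactants: 26 bis(triisopropylsilyl) compound
Product: 27 spiro enamide lactam with diquinane iodomethyl ketone (key-step precursor)
Conditions: N-iodosuccinimide (1.1 equiv), NaHCO3, THF, −78 → −20 °C, dark
Reagents that add atoms: N-iodosuccinimide, O=C1CCC(=O)N1I
Why: Electrophilic α-iodination of the ketone through its silyl enol ether; the unhindered terminal carbon of the silyloxy diene should react faster than the enamide, whose β-carbon C6 is neopentyl.

Step 18
Reactants: 27 spiro enamide lactam with diquinane iodomethyl ketone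
Product: 28 tetracyclic bridged lactam enone (C6–C12 bond formed; C11 ketone; bicyclo[4.3.1] lactam)
Conditions: (Me3Si)3SiH (1.3 equiv, syringe pump), Et3B (0.3 equiv), air, PhMe (0.005 M), rt
Reagents that add atoms: none
Why: Et3B and oxygen start a chain in which the silyl radical abstracts iodine from C12 to give an electrophilic α-keto radical, which adds to C6, the electron-rich β-carbon of the enamide, and the resulting α-amido radical at C7 takes hydrogen from the silane. The closest known reaction type is the tin- or silane-mediated cyclization of α-carbonyl radicals onto enamides, usually run for five- and six-membered rings. The one ring closed is the cycloheptenone (C8–C9=C10–C11–C12–C6–C5), by 7-exo-trig attack, which also turns the lactam into a bicyclo[4.3.1] bridge. The one new stereocenter, C6, is fixed by the spiro carbon C8: the acyl chain sits on C10, cis to C8 on the ring alkene, and can reach only the enamide face that carries the cyclopentene arm, so the C6–C12 bond forms syn to C9. The step needs cyclization to beat direct reduction of the radical and 8-endo attack at C7; the polarity match, the enone that holds C12 within reach of C6, the greater stability of the nitrogen-substituted radical, and slow silane addition at high dilution should secure this.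

Step 19
Reactants: 28 tetracyclic bridged lactam enone
Product: 29 N–H lactam enone
Conditions: (NH4)2Ce(NO3)6 (3 equiv), MeCN/H2O 4:1, 0 °C
Reagents that add atoms: none
Why: Oxidative cleavage of the N-(4-methoxybenzyl) group by single-electron oxidation of the anisole ring and hydrolysis of the N-acyliminium ion; it is done here because the ring alkene is still an electron-poor enone, and the triisopropylsilyl and benzyl ethers should survive.

Step 20
Reactants: 29 N–H lactam enone
Product: 31 tetracyclic lactam with C11 methylene (C9=C10 alkene kept), via allylic alcohol 30 (not isolated)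
Conditions: NaBH4, CeCl3·7H2O, MeOH, −20 °C; then Et3SiH (10 equiv), CF3CO2H (5 equiv), CH2Cl2, −20 → 0 °C
Reagents that add atoms: none
Why: Luche 1,2-reduction gives the allylic alcohol, and ionic hydrogenation through the allyl cation delivers hydride to the less hindered secondary terminus C11, which keeps the tetrasubstituted C9=C10 alkene.

Step 21
Reactants: 31 tetracyclic lactam with C11 methylene
Product: 32 C2 primary alcohol (3-hydroxypropyl on C5)
Conditions: H2 (1 atm), Pd/C, EtOAc, rt
Reagents that add atoms: none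
Why: Hydrogenolysis of the primary benzyl ether; the tetrasubstituted alkene is not hydrogenated under these conditions.

Step 22
Reactants: 32 C2 primary alcohol
Product: 33 C2 aldehyde
Conditions: Dess–Martin periodinane, NaHCO3, CH2Cl2, rt
Reagents that add atoms: none
Why: Dess–Martin oxidation of the primary alcohol to the aldehyde under buffered, non-epimerizing conditions.

Step 23
Reactants: 33 C2 aldehyde; 34 (4S)-4-benzyl-3-propanoyl-1,3-oxazolidin-2-one
Product: 36 syn aldol adduct (C2 R carbinol, C18 methyl, acyl oxazolidinone at C19), via boron enolate 35 (not isolated)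
Conditions: 34 (2.2 equiv), Bu2BOTf, i-Pr2NEt, CH2Cl2, −78 → 0 °C; 33, −78 → 0 °C; pH 7 buffer, MeOH, H2O2
Reagents that add atoms: none
Why: Evans syn aldol reaction: the (Z)-boron enolate reacts through a chair Zimmerman–Traxler transition state on the face opposite the benzyl group of the (S)-auxiliary, which sets C2 and C18 syn under reagent control, independent of the remote core; the excess enolate allows for the lactam N–H.

Step 24
Reactants: 36 syn aldol adduct
Product: 37 C2 benzyl ether
Conditions: benzyl 2,2,2-trichloroacetimidate (2 equiv), CF3SO3H (0.1 equiv), CH2Cl2/cyclohexane, 0 °C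
Reagents that add atoms: benzyl 2,2,2-trichloroacetimidate, N=C(OCc1ccccc1)C(Cl)(Cl)Cl
Why: Acid-catalysed benzylation with the trichloroacetimidate protects the C2 hydroxyl without base (no retro-aldol), so that it cannot compete in steps 26 to 28.

Step 25
Reactants: 37 C2 benzyl ether
Product: 38 C19 primary alcohol
Conditions: NaBH4, THF/H2O 4:1, 0 °C → rt
Reagents that add atoms: none
Why: Borohydride reduction of the N-acyloxazolidinone (the more electrophilic imide carbonyl) to the primary alcohol with release of the auxiliary; the hindered methyl ester and the lactam are not reduced.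

Step 26
Reactants: 38 C19 primary alcohol
Product: 39 C19 mesylate
Conditions: MsCl, Et3N, CH2Cl2, 0 °C
Reagents that add atoms: methanesulfonyl chloride, CS(=O)(=O)Cl
Why: Sulfonylation of the primary alcohol; the lactam N–H is not sulfonylated by mesyl chloride and triethylamine.

Step 27
Reactants: 39 C19 mesylate
Product: 40 pentacyclic lactam (N–C19 bond, nine-membered ring; C2 benzyl ether; C21 silyl ether)
Conditions: KN(SiMe3)2 (1.05 equiv), THF (0.002 M), 0 °C → rt
Reagents that add atoms: none
Why: Intramolecular N-alkylation of the lactam anion (SN2 at the primary C19) at high dilution closes the nine-membered ring; the C4 chain on C5 points over the lactam towards nitrogen, and one equivalent of base deprotonates only the N–H, which is more acidic than the C14 ester hydrogen.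

Step 28
Reactants: 40 pentacyclic lactam
Product: 42 C21 acetate with C2 benzyl ether, via primary alcohol 41 (not isolated)
Conditions: HF·pyridine, THF/pyridine, 0 °C → rt; then Ac2O, DMAP, pyridine, rt
Reagents that add atoms: acetic anhydride, CC(=O)OC(C)=O
Why: Fluoride cleavage of the silyl ether under buffered, non-basic conditions followed by acetylation of the only free hydroxyl (C21) by acyl-transfer catalysis.

Step 29
Reactants: 42 C21 acetate with C2 benzyl ether
Product: 43 CNP0296366.1 (target)
Conditions: H2 (1 atm), Pd(OH)2/C, EtOAc/MeOH, rt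
Reagents that add atoms: none
Why: Hydrogenolysis of the secondary benzyl ether frees the C2 hydroxyl; ester, acetate, lactam and the tetrasubstituted alkene are inert, and the product is the target.

**Compound list**
1 | cyclopent-2-en-1-one | O=C1C=CCC1 | starting material
2 | dimethyl malonate | COC(=O)CC(=O)OC | starting material
3 | dimethyl 2-[(1S)-3-oxocyclopentyl]propanedioate | COC(=O)C(C(=O)OC)[C@H]1CCC(=O)C1 | intermediate
4 | 2-(bromomethyl)prop-2-enoic acid | OC(=O)C(=C)CBr | starting material
5 | 2-{2,2-bis(methoxycarbonyl)-2-[(1S)-3-oxocyclopentyl]ethyl}prop-2-enoic acid | OC(=O)C(=C)CC(C(=O)OC)(C(=O)OC)[C@H]1CCC(=O)C1 | intermediate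
6 | 4-methoxybenzylamine | COc1ccc(CN)cc1 | starting material
7 | dimethyl 2-{2-[(4-methoxybenzyl)carbamoyl]prop-2-en-1-yl}-2-[(1S)-3-oxocyclopentyl]propanedioate | COc1ccc(CNC(=O)C(=C)CC(C(=O)OC)(C(=O)OC)[C@H]2CCC(=O)C2)cc1 | intermediate
8 | keto amide (α-keto N-(4-methoxybenzyl)amide from ozonolysis of 7) | COc1ccc(CNC(=O)C(=O)CC(C(=O)OC)(C(=O)OC)[C@H]2CCC(=O)C2)cc1 | intermediate
9 | bicyclic enone amide (C8=C9, C10 ketone, C8 carboxamide, C14 gem-dimethyl ester, 15S) | COc1ccc(CNC(=O)C2=C3C(=O)CC[C@@H]3C(C(=O)OC)(C(=O)OC)C2)cc1 | intermediate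
10 | allylic alcohol (10R; OH trans to H-15) | COc1ccc(CNC(=O)C2=C3[C@H](O)CC[C@@H]3C(C(=O)OC)(C(=O)OC)C2)cc1 | intermediate
11 | 3-(1,3-dioxolan-2-yl)propanoic acid | OC(=O)CCC1OCCO1 | starting material
12 | C10 allylic 3-(1,3-dioxolan-2-yl)propanoate of 10 | COc1ccc(CNC(=O)C2=C3[C@H](OC(=O)CCC4OCCO4)CC[C@@H]3C(C(=O)OC)(C(=O)OC)C2)cc1 | intermediate
13 | silyl ketene acetal of 12 (N-silylated amide) | COc1ccc(CN([Si](C)(C)C)C(=O)C2=C3[C@H](OC(O[Si](C)(C)C)=CCC4OCCO4)CC[C@@H]3C(C(=O)OC)(C(=O)OC)C2)cc1 | intermediate
14 | Claisen acid (quaternary C8: carboxamide trans to C16, C5 cis to C16; C9=C10; C5 epimer mixture) | COC(=O)C1(C(=O)OC)C[C@](C2=CCC[C@H]12)(C(=O)NCc3ccc(OC)cc3)C(CC4OCCO4)C(=O)O | intermediate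
15 | tert-butyl ester of 14 | COC(=O)C1(C(=O)OC)C[C@](C2=CCC[C@H]12)(C(=O)NCc3ccc(OC)cc3)C(CC4OCCO4)C(=O)OC(C)(C)C | intermediate
16 | isoxazoline (O on C9, C on C10, cis-fused on the H-15 face) | COC(=O)C1(C(=O)OC)C[C@]([C@]23ON=C(C)[C@H]2CC[C@H]13)(C(=O)NCc4ccc(OC)cc4)C(CC5OCCO5)C(=O)OC(C)(C)C | intermediate
17 | hydroxy ketone (C9–OH, C10–acetyl, cis) | COC(=O)C1(C(=O)OC)C[C@]([C@]2(O)[C@@H](C(C)=O)CC[C@H]12)(C(=O)NCc3ccc(OC)cc3)C(CC4OCCO4)C(=O)OC(C)(C)C | intermediate
18 | spiro enamide lactam enone (C5 H(CO2t-Bu) epimer mixture, 10-acetyl, C14 gem-dimethyl ester) | COC(=O)C1(C(=O)OC)C[C@]2(C3=C(C(C)=O)CC[C@H]13)C(=O)N(Cc4ccc(OC)cc4)C=CC2C(=O)OC(C)(C)C | intermediate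
19 | triisopropylsilyl enol ether of 18 | COC(=O)C1(C(=O)OC)C[C@]2(C3=C(C(=C)O[Si](C(C)C)(C(C)C)C(C)C)CC[C@H]13)C(=O)N(Cc4ccc(OC)cc4)C=CC2C(=O)OC(C)(C)C | intermediate
20 | benzyl 3-bromopropyl ether | BrCCCOCc1ccccc1 | starting material
21 | C5-alkylated spiro lactam (CO2t-Bu cis to C9, benzyloxypropyl cis to C13) | COC(=O)C1(C(=O)OC)C[C@]2(C3=C(C(=C)O[Si](C(C)C)(C(C)C)C(C)C)CC[C@H]13)C(=O)N(Cc4ccc(OC)cc4)C=C[C@]2(C(=O)OC(C)(C)C)CCCOCc5ccccc5 | intermediate
22 | C5 carboxylic acid | COC(=O)C1(C(=O)OC)C[C@]2(C3=C(C(=C)O[Si](C(C)C)(C(C)C)C(C)C)CC[C@H]13)C(=O)N(Cc4ccc(OC)cc4)C=C[C@]2(C(=O)O)CCCOCc5ccccc5 | intermediate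
23 | acyl imidazolide of 22 | COC(=O)C1(C(=O)OC)C[C@]2(C3=C(C(=C)O[Si](C(C)C)(C(C)C)C(C)C)CC[C@H]13)C(=O)N(Cc4ccc(OC)cc4)C=C[C@]2(C(=O)n5ccnc5)CCCOCc6ccccc6 | intermediate
24 | C21 primary alcohol | COC(=O)C1(C(=O)OC)C[C@]2(C3=C(C(=C)O[Si](C(C)C)(C(C)C)C(C)C)CC[C@H]13)C(=O)N(Cc4ccc(OC)cc4)C=C[C@]2(CO)CCCOCc5ccccc5 | intermediate
25 | methyl ketone mono ester (C14 ester cis to C5) | COC(=O)[C@@H]1C[C@]2(C3=C(C(C)=O)CC[C@H]13)C(=O)N(Cc4ccc(OC)cc4)C=C[C@]2(CO)CCCOCc5ccccc5 | intermediate
26 | bis(triisopropylsilyl) compound (C21 silyl ether, silyl enol ether) | COC(=O)[C@@H]1C[C@]2(C3=C(C(=C)O[Si](C(C)C)(C(C)C)C(C)C)CC[C@H]13)C(=O)N(Cc4ccc(OC)cc4)C=C[C@]2(CO[Si](C(C)C)(C(C)C)C(C)C)CCCOCc5ccccc5 | intermediate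
27 | spiro enamide lactam with diquinane iodomethyl ketone | COC(=O)[C@@H]1C[C@]2(C3=C(C(=O)CI)CC[C@H]13)C(=O)N(Cc4ccc(OC)cc4)C=C[C@]2(CO[Si](C(C)C)(C(C)C)C(C)C)CCCOCc5ccccc5 | intermediate
28 | tetracyclic bridged lactam enone | COC(=O)[C@@H]1C[C@@]23C(=O)N(Cc4ccc(OC)cc4)C[C@@H](CC(=O)C5=C2[C@@H]1CC5)[C@]3(CO[Si](C(C)C)(C(C)C)C(C)C)CCCOCc6ccccc6 | intermediate
29 | N–H lactam enone | COC(=O)[C@@H]1C[C@@]23C(=O)NC[C@@H](CC(=O)C4=C2[C@@H]1CC4)[C@]3(CO[Si](C(C)C)(C(C)C)C(C)C)CCCOCc5ccccc5 | intermediate
30 | C11 allylic alcohol (epimer mixture) | COC(=O)[C@@H]1C[C@@]23C(=O)NC[C@@H](CC(O)C4=C2[C@@H]1CC4)[C@]3(CO[Si](C(C)C)(C(C)C)C(C)C)CCCOCc5ccccc5 | intermediate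
31 | tetracyclic lactam with C11 methylene | COC(=O)[C@@H]1C[C@@]23C(=O)NC[C@@H](CCC4=C2[C@@H]1CC4)[C@]3(CO[Si](C(C)C)(C(C)C)C(C)C)CCCOCc5ccccc5 | intermediate
32 | C2 primary alcohol | COC(=O)[C@@H]1C[C@@]23C(=O)NC[C@@H](CCC4=C2[C@@H]1CC4)[C@]3(CO[Si](C(C)C)(C(C)C)C(C)C)CCCO | intermediate
33 | C2 aldehyde | COC(=O)[C@@H]1C[C@@]23C(=O)NC[C@@H](CCC4=C2[C@@H]1CC4)[C@]3(CO[Si](C(C)C)(C(C)C)C(C)C)CCC=O | intermediate
34 | (4S)-4-benzyl-3-propanoyl-1,3-oxazolidin-2-one | CCC(=O)N1C(=O)OC[C@@H]1Cc1ccccc1 | starting material
35 | (Z)-dibutylboron enolate of 34 | C/C=C(\OB(CCCC)CCCC)N1C(=O)OC[C@@H]1Cc1ccccc1 | intermediate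
36 | syn aldol adduct | COC(=O)[C@@H]1C[C@@]23C(=O)NC[C@@H](CCC4=C2[C@@H]1CC4)[C@]3(CO[Si](C(C)C)(C(C)C)C(C)C)CC[C@@H](O)[C@H](C)C(=O)N5C(=O)OC[C@@H]5Cc6ccccc6 | intermediate
37 | C2 benzyl ether of 36 | COC(=O)[C@@H]1C[C@@]23C(=O)NC[C@@H](CCC4=C2[C@@H]1CC4)[C@]3(CO[Si](C(C)C)(C(C)C)C(C)C)CC[C@@H](OCc5ccccc5)[C@H](C)C(=O)N6C(=O)OC[C@@H]6Cc7ccccc7 | intermediate
38 | C19 primary alcohol | COC(=O)[C@@H]1C[C@@]23C(=O)NC[C@@H](CCC4=C2[C@@H]1CC4)[C@]3(CO[Si](C(C)C)(C(C)C)C(C)C)CC[C@@H](OCc5ccccc5)[C@H](C)CO | intermediate
39 | C19 mesylate | COC(=O)[C@@H]1C[C@@]23C(=O)NC[C@@H](CCC4=C2[C@@H]1CC4)[C@]3(CO[Si](C(C)C)(C(C)C)C(C)C)CC[C@@H](OCc5ccccc5)[C@H](C)COS(C)(=O)=O | intermediate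
40 | pentacyclic lactam (C2 benzyl ether, C21 silyl ether) | COC(=O)[C@@H]1C[C@@]23C(=O)N4C[C@@H](CCC5=C2[C@@H]1CC5)[C@]3(CO[Si](C(C)C)(C(C)C)C(C)C)CC[C@@H](OCc6ccccc6)[C@H](C)C4 | intermediate
41 | C21 primary alcohol of the pentacycle | COC(=O)[C@@H]1C[C@@]23C(=O)N4C[C@@H](CCC5=C2[C@@H]1CC5)[C@]3(CO)CC[C@@H](OCc6ccccc6)[C@H](C)C4 | intermediate
42 | C21 acetate with C2 benzyl ether | COC(=O)[C@@H]1C[C@@]23C(=O)N4C[C@@H](CCC5=C2[C@@H]1CC5)[C@]3(COC(C)=O)CC[C@@H](OCc6ccccc6)[C@H](C)C4 | intermediate
43 | CNP0296366.1 | COC(=O)[C@@H]1C[C@@]23C(=O)N4C[C@@H](CCC5=C2[C@@H]1CC5)[C@]3(COC(C)=O)CC[C@@H](O)[C@H](C)C4 | target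

**Step count and risks**
Total steps: 29. Longest linear sequence: 29 steps (from 1 to 43).

Steps most likely to fail:

Step 18 (key step). The α-keto radical may take hydrogen from the silane before the slow seven-membered closure, or shift a hydrogen intramolecularly, so that simple reduction of the iodide wins. Fallback: a xanthate group-transfer cyclization, which has no hydrogen donor in its chain-carrying steps. Iodide 27 is treated with KSC(S)OEt in acetone to give the S-(2-oxoalkyl) O-ethyl xanthate F1. Dilauroyl peroxide, added in portions in refluxing 1,2-dichloroethane, should transfer the xanthate across the enamide and give the cyclized C7 xanthate F2. (Me3Si)3SiH with AIBN in toluene at 80 °C then removes the xanthate and returns to 28.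

Step 27. Intermolecular N-alkylation (oligomers), E2 loss of the mesylate or base-mediated epimerization at C14 may outrun the entropically slow nine-membered closure. Fallback: acid-mediated reductive N-alkylation through an N-acyliminium ion, with no strong base. Alcohol 38 is oxidized with Dess–Martin periodinane to the C19 aldehyde F3. F3 is treated at high dilution with Et3SiH and CF3CO2H in CH2Cl2; reversible N-acyl hemiaminal formation across the ring and irreversible hydride capture should give 40.

Step 9. Dimerization of the nitrile oxide may outrun cycloaddition at the hindered trisubstituted alkene, or the dipole may add with reversed orientation. Fallback: an epoxide route to the same aldol. Alkene 15 is epoxidized with mCPBA on the convex face to the C9–C10 epoxide F4. Et2AlC≡CSiMe3 in toluene at 0 °C should open F4 at the less hindered C10 to give the trans hydroxy silylalkyne F5. K2CO3 in MeOH gives the terminal alkyne F6, and Ph3PAuNTf2-catalysed hydration in wet dioxane gives the hydroxy ketone F7, the C10 epimer of 17. Under the pyridinium tosylate conditions of step 10, F7 gives 18.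

Further compounds
F1 | step 18 | S-(2-oxoalkyl) O-ethyl xanthate of the key-step precursor | COC(=O)[C@@H]1C[C@]2(C3=C(C(=O)CSC(=S)OCC)CC[C@H]13)C(=O)N(Cc4ccc(OC)cc4)C=C[C@]2(CO[Si](C(C)C)(C(C)C)C(C)C)CCCOCc5ccccc5
F2 | step 18 | cyclized C7 xanthate | COC(=O)[C@@H]1C[C@@]23C(=O)N(Cc4ccc(OC)cc4)C(SC(=S)OCC)[C@@H](CC(=O)C5=C2[C@@H]1CC5)[C@]3(CO[Si](C(C)C)(C(C)C)C(C)C)CCCOCc6ccccc6
F3 | step 27 | C19 aldehyde | COC(=O)[C@@H]1C[C@@]23C(=O)NC[C@@H](CCC4=C2[C@@H]1CC4)[C@]3(CO[Si](C(C)C)(C(C)C)C(C)C)CC[C@@H](OCc5ccccc5)[C@H](C)C=O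
F4 | step 9 | C9–C10 epoxide | COC(=O)C1(C(=O)OC)C[C@]([C@]23O[C@H]2CC[C@H]13)(C(=O)NCc4ccc(OC)cc4)C(CC5OCCO5)C(=O)OC(C)(C)C
F5 | step 9 | trans hydroxy silylalkyne | COC(=O)C1(C(=O)OC)C[C@]([C@]2(O)[C@H](C#C[Si](C)(C)C)CC[C@H]12)(C(=O)NCc3ccc(OC)cc3)C(CC4OCCO4)C(=O)OC(C)(C)C
F6 | step 9 | terminal alkyne | COC(=O)C1(C(=O)OC)C[C@]([C@]2(O)[C@H](C#C)CC[C@H]12)(C(=O)NCc3ccc(OC)cc3)C(CC4OCCO4)C(=O)OC(C)(C)C
F7 | step 9 | hydroxy ketone, C10 epimer of 17 | COC(=O)C1(C(=O)OC)C[C@]([C@]2(O)[C@H](C(C)=O)CC[C@H]12)(C(=O)NCc3ccc(OC)cc3)C(CC4OCCO4)C(=O)OC(C)(C)C
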